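## Retrosynthetic overview

1. The last cut is the C6–prenyl bond. The precursor, (4R)-8-benzoyl-5,7-dihydroxy-4-phenylchroman-2-one, has only one free ring carbon, so late C-prenylation has a single carbon site.
2. The key cut takes C4–C4a and O1–C2 together, so the whole lactone ring forms in one operation. The partners are symmetric 2,4,6-trihydroxybenzophenone and PhC≡C–CHO, joined through a chiral cinnamoyl azolium. The arene is dearomatised in the C–C bond-forming event, loses its symmetry for good, and C4 is set as (R).
3. 2,4,6-Trihydroxybenzophenone comes from phloroglucinol and benzoyl chloride by Friedel–Crafts acylation.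
4. Ring order: all three benzene rings are bought. The dihydropyranone is the only ring built, in step 2.

Assumption: the (5aR,10bS)-N-mesityl aminoindanol triazolium chloride, [Cl-].c1[n+](-c2c(C)cc(C)cc2C)nc2n1[C@H]1c3ccccc3C[C@H]1OC2, is taken to leave the Re face of Cβ of the bound cinnamoyl unit open (C=O syn to the indane-bearing nitrogen, s-cis enone, indane over the Si face); if the first run gives the (S)-lactone, the equally available (5aS,10bR) salt is used and nothing else changes.

## Route

Step 1
Reactants: 1 phloroglucinol; 2 benzoyl chloride
Product: 3 phlorobenzophenone (2,4,6-trihydroxybenzophenone)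
Conditions: AlCl3 (3.5 equiv), PhNO2–CH2Cl2, 0 → 60 °C; aq HCl
Reagents that add atoms: benzoyl chloride (2), O=C(Cl)c1ccccc1
Why: Friedel–Crafts acylation of the threefold-activated ring stops after one benzoyl group because the aluminium-chelated aryl ketone is deactivated, any O-benzoate is carried to carbon by Fries rearrangement under the same conditions, and no stereocentre is formed.

Step 2
Reactants: 3 phlorobenzophenone (1.3 equiv); 4 3-phenylpropiolaldehyde (1.0 equiv)
Product: 7 (4R)-8-benzoyl-5,7-dihydroxy-4-phenylchroman-2-one, via cinnamoyl azolium chloride 5 (not isolated), via dearomatised dienone adduct 6 (not isolated)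
Conditions: (5aR,10bS)-N-mesityl aminoindanol triazolium chloride (10 mol %), no added base, 4 Å MS, PhMe–THF 4:1, 40 °C, 36 h
Reagents that add atoms: 3-phenylpropiolaldehyde (4), O=CC#Cc1ccccc1
Why: Proposed new method: the carbene converts ynal 4 by internal redox into (E)-cinnamoyl azolium 5; a phenol OH of 3 (a stable enol of pKa about 8, the same window as kojic acids and 1,3-dicarbonyls) adds to its C=O, and the hemiacetal undergoes a Coates–Claisen-type [3,3] shift (kinetically equivalent to conjugate addition) that forms C4–C4a at either of the two equivalent ring CH carbons and gives the non-aromatic dienone 6, which re-aromatises and lactonises with release of the carbene; the indane wall covers the Si face of Cβ, so the ring carbon arrives on the Re face and C4 is set as (R); O-cinnamoylation is not a dead end because aryl esters of so acidic a phenol are re-ionised by the carbene, and the same reversibility lets the acyl group settle on the less acidic oxygen ortho to the benzoyl group (8-benzoyl isomer) while the most acidic para OH stays free, as in Pechmann closures of 2-acylphloroglucinols; closest known reaction type: NHC-catalysed redox annulation of ynals with kojic acids, 2-naphthols and 1,3-dicarbonyls to enantioenriched dihydropyranones.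

Step 3
Reactants: 7 (4R)-8-benzoyl-5,7-dihydroxy-4-phenylchroman-2-one; 8 prenyl bromide
Product: 10 (4R)-8-benzoyl-5,7-dihydroxy-6-(3-methylbut-2-en-1-yl)-4-phenylchroman-2-one (target), via sodium 5-phenoxide 9 (not isolated)
Conditions: NaH (1.05 equiv), PhMe, 0 °C → rt; then 8 (1.2 equiv), rt → 45 °C
Reagents that add atoms: prenyl bromide (8), CC(C)=CCBr
Why: This is a heterogeneous phenoxide C-alkylation (Kornblum-type ortho-alkylation): the suspended tight sodium ion pair 9 shields oxygen, C6 is the only free ring carbon and lies between two oxygens, SN2 attack at the primary carbon gives the linear prenyl group, the non-nucleophilic base leaves the lactone closed so its regiochemistry cannot scramble, and C4 is not touched.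

## Compound list

1 | phloroglucinol (benzene-1,3,5-triol) | Oc1cc(O)cc(O)c1 | starting material
2 | benzoyl chloride | O=C(Cl)c1ccccc1 | starting material
3 | phlorobenzophenone (2,4,6-trihydroxybenzophenone) | O=C(c1ccccc1)c1c(O)cc(O)cc1O | intermediate
4 | 3-phenylpropiolaldehyde (3-phenylprop-2-ynal) | O=CC#Cc1ccccc1 | starting material
5 | (E)-cinnamoyl triazolium chloride formed from 4 and the (5aR,10bS) carbene | [Cl-].O=C(/C=C/c1ccccc1)c1[n+](-c2c(C)cc(C)cc2C)nc2n1[C@H]1c3ccccc3C[C@H]1OC2 | intermediate (not isolated)
6 | dearomatised adduct: 4-benzoyl-3,5-dihydroxycyclohexa-2,4-dien-1-one carrying at its sp3 C6 the chain CH(Ph)–CH=C(O−)–azolium; the benzylic carbon is arranged as C4 of 7; ring C6 and the enolate geometry are left open because both are erased on re-aromatisation | O=C1C=C(O)C(C(=O)c2ccccc2)=C(O)C1[C@@H](c1ccccc1)C=C([O-])c1[n+](-c2c(C)cc(C)cc2C)nc2n1[C@H]1c3ccccc3C[C@H]1OC2 | intermediate (not isolated)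
7 | (4R)-8-benzoyl-5,7-dihydroxy-4-phenylchroman-2-one | c1c(O)c(C(=O)c2ccccc2)c2c(c1O)[C@@H](c1ccccc1)CC(=O)O2 | intermediate
8 | prenyl bromide (1-bromo-3-methylbut-2-ene) | CC(C)=CCBr | starting material
9 | sodium salt of 7, deprotonated at the 5-OH (para to the benzoyl group), (4R) | [Na+].c1c(O)c(C(=O)c2ccccc2)c2c(c1[O-])[C@@H](c1ccccc1)CC(=O)O2 | intermediate (not isolated)
10 | (4R)-8-benzoyl-5,7-dihydroxy-6-(3-methylbut-2-en-1-yl)-4-phenyl-3,4-dihydro-2H-chromen-2-one | CC(C)=CCc1c(O)c(C(=O)c2ccccc2)c2c(c1O)[C@@H](c1ccccc1)CC(=O)O2 | target

## Counts

Total step count: 3. Longest linear sequence: 3 (1 → 3 → 7 → 10).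

## Steps most likely to fail

**Step 2 (highest risk).**
- The ring carbon of 3 may be too poor a partner, so that only aryl cinnamates build up.
- Closure may stop on the para oxygen and give the 6-benzoyl lactone.
- The ee may be moderate for this new nucleophile class.

The fallback forms the C4–phenyl bond instead of C4–C4a. It sets out from 3. Pd(OAc)2-catalysed hydroarylation–lactonisation with ethyl propiolate in TFA–CH2Cl2 gives 8-benzoyl-5,7-dihydroxy-2H-chromen-2-one F1. Hayashi–Miyaura 1,4-addition of phenylboronic acid follows, with Rh(acac)(C2H4)2 and (R)-SEGPHOS in dioxane–H2O at 60 °C. (R)-SEGPHOS is the ligand enantiomer that gives (R)-4-arylchroman-2-ones from simple coumarins. This returns to the route at 7.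

**Step 3.**
- O-Prenylation of the acidic 5-OH may compete with C-alkylation.
- A second prenylation at C6 would give a gem-diprenyl dienone.
- The delocalised phenoxide may react slowly.

The fallback changes the order of events. It sets out from 3. Prenyl bromide 8 in aqueous KOH at 0 °C, the standard C-prenylation of acylphloroglucinols, gives 3-prenyl-2,4,6-trihydroxybenzophenone F2, which is separated from the diprenyl by-product. The carbene annulation of step 2 with 4 is then run on F2, whose single free ring carbon takes the cinnamoyl unit. This returns to the route directly at 10, with the stereocentre made in the last operation.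

**Step 1.**
- Over-benzoylation may occur.
- O-benzoates may persist.
- Removal of nitrobenzene is laborious and can cost yield.

The fallback changes the electrophile to a nitrile (Houben–Hoesch reaction). It sets out from 1. Benzonitrile, ZnCl2 and dry HCl in Et2O at 0 °C precipitate phenyl(2,4,6-trihydroxyphenyl)methaniminium chloride F3, which cannot react a second time. Boiling F3 in water hydrolyses it and returns to the route at 3.

## Further compounds

F1 | step 2 | 8-benzoyl-5,7-dihydroxy-2H-chromen-2-one | O=C1C=Cc2c(O)cc(O)c(C(=O)c3ccccc3)c2O1
F2 | step 3 | 3-(3-methylbut-2-en-1-yl)-2,4,6-trihydroxybenzophenone | CC(C)=CCc1c(O)cc(O)c(C(=O)c2ccccc2)c1O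
F3 | step 1 | phenyl(2,4,6-trihydroxyphenyl)methaniminium chloride | [Cl-].[NH2+]=C(c1ccccc1)c1c(O)cc(O)cc1O
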